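The plan disconnects the C6–O bond of the cyclopentane ring of the cyclopenta[c]pyridine back to a C6=C7 alkene and a free carboxyl on C5. Because the C6 acetoxy oxygen and the C5 ester carbon lie on the same face of that ring, iodine-triggered closure of the C5 acid onto C6 sets C6 relative to C5, stores the new oxygen as a β-lactone and leaves an iodide on C7 as the seed of the ketone. The substrate is an enantioenriched 3-chloro-6-methyl-5-silyloxy-5H-cyclopenta[c]pyridine-5-carboxylic acid, reached through Dieckmann closure and catalytic asymmetric C5 hydroxylation; the dienyl chain is added last by Suzuki coupling.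

Key step: step 9

Assumption: in step 4 the cinchona base is taken to be the one that favours the (5R) alcohol; the first run shows whether that is hydroquinidine or hydroquinine.
Remark: locants are those of cyclopenta[c]pyridine (C1, N2, C3, C4, C4a, C5, C6, C7, C7a). The CIP letter at C5 changes along the route (R in 8–10, S in 11–13, R from 14 on) through priority changes only; the spatial arrangement stays the same.

Step 1
Reactants: 1 5-bromo-2-chloro-4-methylpyridine; 2 di-tert-butyl dicarbonate
Product: 3 tert-butyl 2-(5-bromo-2-chloropyridin-4-yl)acetate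
Conditions: LiN(iPr)2 (2.1 equiv), THF, −78 °C; then 2 (1.05 equiv), −78 → −40 °C
Reagents that add atoms: none
Why: Lateral lithiation of the 4-methyl group (a picolyl anion stabilised by the ring nitrogen and both halogens) followed by C-acylation with the dicarbonate; the second equivalent of amide absorbs the more acidic product and so prevents double acylation.

Step 2
Reactants: 3 tert-butyl 2-(5-bromo-2-chloropyridin-4-yl)acetate; 4 methyl bromoacetate
Product: 6 tert-butyl 2-[2-chloro-5-(2-methoxy-2-oxoethyl)pyridin-4-yl]acetate, via (2-methoxy-2-oxoethyl)zinc bromide 5 (not isolated)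
Conditions: Zn dust, Me3SiCl (cat.), THF, 40 °C (4 → 5, 2 equiv); then 3, Pd[P(tBu)3]2 (3 mol%), THF, 25 °C
Reagents that add atoms: none
Why: Reformatsky reagent formation followed by Negishi coupling, in which zerovalent palladium should insert into the C–Br bond well before the C–Cl bond at room temperature and the weakly basic zinc enolate tolerates the acidic CH2 of 3 where alkali-metal enolates would not.

Step 3
Reactants: 6 tert-butyl 2-[2-chloro-5-(2-methoxy-2-oxoethyl)pyridin-4-yl]acetate
Product: 7 tert-butyl 3-chloro-6-oxo-6,7-dihydro-5H-cyclopenta[c]pyridine-5-carboxylate (largely as its enol)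
Conditions: KOtBu (1.5 equiv), THF, 0 → 25 °C; then aq. HCl to pH 4
Reagents that add atoms: none
Why: Dieckmann condensation in which the enolate next to the tert-butyl ester attacks the far more electrophilic methyl ester in a 5-exo-trig closure, and deprotonation of the β-keto ester drives the equilibrium.

Step 4
Reactants: 7 tert-butyl 3-chloro-6-oxo-6,7-dihydro-5H-cyclopenta[c]pyridine-5-carboxylate
Product: 8 tert-butyl (5R)-3-chloro-5-hydroxy-6-oxo-6,7-dihydro-5H-cyclopenta[c]pyridine-5-carboxylate
Conditions: cumene hydroperoxide (1.1 equiv), hydroquinidine or hydroquinine (20 mol%, the pseudoenantiomer that furnishes (5R)-8), CH2Br2, 0 → 25 °C, argon, dark; recrystallisation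
Reagents that add atoms: cumene hydroperoxide CC(C)(OO)c1ccccc1
Why: Organocatalytic electrophilic α-hydroxylation of a cyclic β-keto ester, in which the protonated cinchona base pairs with the enolate and shields one face of C5 so that the peroxide oxygen arrives on the other; C5 is thus set under catalyst control, the bulky tert-butyl ester sharpens the discrimination and crystallisation should raise the ee.

Step 5
Reactants: 8 tert-butyl (5R)-3-chloro-5-hydroxy-6-oxo-6,7-dihydro-5H-cyclopenta[c]pyridine-5-carboxylate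
Product: 9 tert-butyl (5R)-3-chloro-6-oxo-5-[(triethylsilyl)oxy]-6,7-dihydro-5H-cyclopenta[c]pyridine-5-carboxylate
Conditions: Et3SiOTf (1.1 equiv), 2,6-lutidine (2 equiv), CH2Cl2, −78 → −20 °C
Reagents that add atoms: triethylsilyl trifluoromethanesulfonate CC[Si](CC)(CC)OS(=O)(=O)C(F)(F)F
Why: Silyl triflate silylation of a hindered tertiary alcohol; at −78 °C with 2,6-lutidine the O–H should react faster than the ketone is enolised, and any silyl enol ether is hydrolysed on work-up.

Step 6
Reactants: 9 tert-butyl (5R)-3-chloro-6-oxo-5-[(triethylsilyl)oxy]-6,7-dihydro-5H-cyclopenta[c]pyridine-5-carboxylate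
Product: 10 tert-butyl (5R)-3-chloro-5-[(triethylsilyl)oxy]-6-{[(trifluoromethyl)sulfonyl]oxy}-5H-cyclopenta[c]pyridine-5-carboxylate
Conditions: KN(SiMe3)2 (1.1 equiv), THF, −78 °C; then PhNTf2 (1.15 equiv), −78 → 0 °C
Reagents that add atoms: N-phenylbis(trifluoromethanesulfonimide) O=S(=O)(N(c1ccccc1)S(=O)(=O)C(F)(F)F)C(F)(F)F
Why: Enolate O-triflation with fixed regiochemistry, since only C7 carries α-hydrogens and the single enolate is trapped on oxygen by the triflimide.

Step 7
Reactants: 10 tert-butyl (5R)-3-chloro-5-[(triethylsilyl)oxy]-6-{[(trifluoromethyl)sulfonyl]oxy}-5H-cyclopenta[c]pyridine-5-carboxylate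
Product: 11 tert-butyl (5S)-3-chloro-6-methyl-5-[(triethylsilyl)oxy]-5H-cyclopenta[c]pyridine-5-carboxylate
Conditions: MeZnCl (1.5 equiv), Pd(PPh3)4 (5 mol%), THF, 0 → 25 °C
Reagents that add atoms: methylzinc chloride C[Zn]Cl
Why: Negishi coupling of a vinyl triflate, in which oxidative addition of zerovalent palladium to the C6–OTf bond is fast at room temperature while the C3–Cl bond stays intact, and the quaternary C5 rules out any double-bond shift.

Step 8
Reactants: 11 tert-butyl (5S)-3-chloro-6-methyl-5-[(triethylsilyl)oxy]-5H-cyclopenta[c]pyridine-5-carboxylate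
Product: 13 (5S)-3-chloro-6-methyl-5-[(triethylsilyl)oxy]-5H-cyclopenta[c]pyridine-5-carboxylic acid, via trimethylsilyl ester 12 (not isolated)
Conditions: Me3SiOTf (2.5 equiv), 2,6-lutidine (4 equiv), CH2Cl2, 0 °C; then pH 5 phosphate buffer, 0 °C; used at once
Reagents that add atoms: none
Why: Silyl-triflate-mediated tert-butyl ester cleavage (carbonyl O-silylation, loss of isobutene, hydrolysis of the silyl ester on work-up) spares the tertiary silyl ether that protic acid would remove, and ionisation at C5 is blocked because it would create an antiaromatic aza-indenyl cation.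

Step 9
Reactants: 13 (5S)-3-chloro-6-methyl-5-[(triethylsilyl)oxy]-5H-cyclopenta[c]pyridine-5-carboxylic acid
Product: 14 (5R,6S,7S)-3-chloro-6-hydroxy-7-iodo-6-methyl-5-[(triethylsilyl)oxy]-6,7-dihydro-5H-cyclopenta[c]pyridine-5-carboxylic acid β-lactone (cis-fused; iodine trans to the lactone oxygen)
Conditions: I2 (3 equiv), sat. aq. NaHCO3/CH2Cl2 (two-phase), 0 °C, dark
Reagents that add atoms: iodine II
Why: Iodine adds reversibly to the C6=C7 bond, and only the iodonium ion on the face opposite the C5 carboxylate (the silyloxy face) can be opened, by attack of a carboxylate oxygen on the tertiary C6. This is the kinetic iodolactonisation of an α,α-disubstituted β,γ-unsaturated acid to a β-lactone under two-phase bicarbonate conditions. The oxetanone closes in the 4-exo mode, whereas attack at C7 would demand a 2-oxabicyclo[2.1.1]hexanone and is excluded by strain. C6 is set by the tether, since the oxygen can only arrive from the face that carries the C5 carboxyl and so ends cis to the carboxyl carbon and trans to the silyl ether; C7 is set by anti opening of the iodonium ion, which places iodine trans to the new C6–O bond. The step needs kinetic control and chemoselectivity for the alkene: the CH2Cl2 layer withdraws the neutral lactone from iodide and base, the 3-chloro substituent leaves the ring nitrogen too weakly basic to bind iodine, and the silyl ether keeps the C5 oxygen from competing as a nucleophile.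

Step 10
Reactants: 14 (5R,6S,7S)-3-chloro-6-hydroxy-7-iodo-6-methyl-5-[(triethylsilyl)oxy]-6,7-dihydro-5H-cyclopenta[c]pyridine-5-carboxylic acid β-lactone
Product: 16 (5R,6S)-3-chloro-6-hydroxy-6-methyl-7-oxo-5-[(triethylsilyl)oxy]-6,7-dihydro-5H-cyclopenta[c]pyridine-5-carboxylic acid β-lactone, via alkoxysulfonium tetrafluoroborate 15 (not isolated)
Conditions: AgBF4 (2 equiv), DMSO, 25 °C, dark; then Et3N (4 equiv), 25 °C
Reagents that add atoms: dimethyl sulfoxide CS(C)=O
Why: Silver-assisted Kornblum oxidation, in which the silver ion removes the benzylic iodide as AgI (also taking away the iodide that could reverse the lactonisation), DMSO captures C7 as the alkoxysulfonium salt and Et3N collapses it to the ketone; C7 has no β-hydrogen, so elimination cannot compete.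

Step 11
Reactants: 16 (5R,6S)-3-chloro-6-hydroxy-6-methyl-7-oxo-5-[(triethylsilyl)oxy]-6,7-dihydro-5H-cyclopenta[c]pyridine-5-carboxylic acid β-lactone
Product: 17 methyl (5R,6S)-3-chloro-6-hydroxy-6-methyl-7-oxo-5-[(triethylsilyl)oxy]-6,7-dihydro-5H-cyclopenta[c]pyridine-5-carboxylate
Conditions: MeOH/THF (3:1), K2CO3 (0.2 equiv), −20 → 0 °C; pH 7 buffer
Reagents that add atoms: methanol CO
Why: Base-catalysed alcoholysis of a strained β-lactone by acyl–oxygen cleavage leaves the C6–O bond and hence the C6 configuration untouched, while low temperature and catalytic base should avoid displacement of the activated C3 chloride and retro-aldol opening of the tertiary alkoxide.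

Step 12
Reactants: 17 methyl (5R,6S)-3-chloro-6-hydroxy-6-methyl-7-oxo-5-[(triethylsilyl)oxy]-6,7-dihydro-5H-cyclopenta[c]pyridine-5-carboxylate
Product: 18 methyl (5R,6S)-6-(acetyloxy)-3-chloro-6-methyl-7-oxo-5-[(triethylsilyl)oxy]-6,7-dihydro-5H-cyclopenta[c]pyridine-5-carboxylate
Conditions: Ac2O (5 equiv), Et3N (6 equiv), DMAP (0.5 equiv), CH2Cl2, 25 → 35 °C
Reagents that add atoms: acetic anhydride CC(=O)OC(C)=O
Why: DMAP-catalysed acyl transfer to the only free hydroxyl; neither the ketone nor the ester has an α-hydrogen, so the amine base cannot epimerise anything.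

Step 13
Reactants: 19 (S)-2-methylbutan-1-ol; 20 ethyl 2-(triphenyl-λ5-phosphanylidene)propanoate
Product: 22 ethyl (2E,4S)-2,4-dimethylhex-2-enoate, via (S)-2-methylbutanal 21 (not isolated)
Conditions: TEMPO (10 mol%), PhI(OAc)2 (1.1 equiv), CH2Cl2, 25 °C; then 20 (1.3 equiv), 25 → 40 °C
Reagents that add atoms: none
Why: Nitroxyl-catalysed oxidation should give the α-chiral aldehyde without epimerisation, and the stabilised ylide added to the same flask gives the (E)-trisubstituted enoate in a Wittig reaction.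

Step 14
Reactants: 22 ethyl (2E,4S)-2,4-dimethylhex-2-enoate
Product: 23 (2E,4S)-2,4-dimethylhex-2-en-1-ol
Conditions: iBu2AlH (2.2 equiv), CH2Cl2, −78 °C; aq. potassium sodium tartrate
Reagents that add atoms: none
Why: 1,2-Reduction of the enoate by the aluminium hydride at low temperature gives the allylic alcohol and leaves the alkene alone.

Step 15
Reactants: 23 (2E,4S)-2,4-dimethylhex-2-en-1-ol
Product: 24 (2E,4S)-2,4-dimethylhex-2-enal
Conditions: MnO2 (15 equiv), CH2Cl2, 25 °C
Reagents that add atoms: none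
Why: Allylic oxidation by MnO2 is selective and neutral, so the alkene geometry and the stereocentre are kept.

Step 16
Reactants: 24 (2E,4S)-2,4-dimethylhex-2-enal; 25 2,2'-methylenebis(4,4,5,5-tetramethyl-1,3,2-dioxaborolane)
Product: 26 2-[(1E,3E,5S)-3,5-dimethylhepta-1,3-dien-1-yl]-4,4,5,5-tetramethyl-1,3,2-dioxaborolane
Conditions: lithium 2,2,6,6-tetramethylpiperidide (1.2 equiv), 25 (1.2 equiv), THF, 0 °C; then 24, −78 → 25 °C
Reagents that add atoms: none
Why: Boron–Wittig reaction, in which the α-boryl carbanion of the geminal bis(boronate) adds 1,2 to the enal and syn B–O elimination favours the trans alkenyl boronate, with the remote stereocentre untouched.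

Step 17
Reactants: 18 methyl (5R,6S)-6-(acetyloxy)-3-chloro-6-methyl-7-oxo-5-[(triethylsilyl)oxy]-6,7-dihydro-5H-cyclopenta[c]pyridine-5-carboxylate; 26 2-[(1E,3E,5S)-3,5-dimethylhepta-1,3-dien-1-yl]-4,4,5,5-tetramethyl-1,3,2-dioxaborolane
Product: 27 methyl (5R,6S)-6-(acetyloxy)-3-[(1E,3E,5S)-3,5-dimethylhepta-1,3-dien-1-yl]-6-methyl-7-oxo-5-[(triethylsilyl)oxy]-6,7-dihydro-5H-cyclopenta[c]pyridine-5-carboxylate
Conditions: Pd(dppf)Cl2 (5 mol%), K3PO4 (2 equiv), THF/H2O (10:1), 50 °C
Reagents that add atoms: none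
Why: Suzuki–Miyaura coupling at a C3–Cl bond that is α to the ring nitrogen and para to the acyl-bearing C7a, so oxidative addition to zerovalent palladium is easy, the alkenyl group transfers with retention of geometry and phosphate is mild enough for the tertiary acetate and the methyl ester.

Step 18
Reactants: 27 methyl (5R,6S)-6-(acetyloxy)-3-[(1E,3E,5S)-3,5-dimethylhepta-1,3-dien-1-yl]-6-methyl-7-oxo-5-[(triethylsilyl)oxy]-6,7-dihydro-5H-cyclopenta[c]pyridine-5-carboxylate
Product: 28 methyl (5R,6S)-6-(acetyloxy)-3-[(1E,3E,5S)-3,5-dimethylhepta-1,3-dien-1-yl]-5-hydroxy-6-methyl-7-oxo-6,7-dihydro-5H-cyclopenta[c]pyridine-5-carboxylate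
Conditions: HF·pyridine, pyridine, THF, 0 → 25 °C
Reagents that add atoms: none
Why: Fluoride cleavage of the silyl ether under buffered, non-basic conditions avoids the retro-aldol opening that a C5 alkoxide of this β-hydroxy ketone could undergo, and the trans arrangement of the C5 and C6 oxygens prevents acetyl migration.

Compound list
1 | 5-bromo-2-chloro-4-methylpyridine | Cc1cc(Cl)ncc1Br | starting material
2 | di-tert-butyl dicarbonate | CC(C)(C)OC(=O)OC(=O)OC(C)(C)C | starting material
3 | tert-butyl 2-(5-bromo-2-chloropyridin-4-yl)acetate | CC(C)(C)OC(=O)Cc1cc(Cl)ncc1Br | intermediate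
4 | methyl bromoacetate | COC(=O)CBr | starting material
5 | (2-methoxy-2-oxoethyl)zinc bromide | COC(=O)C[Zn]Br | intermediate
6 | tert-butyl 2-[2-chloro-5-(2-methoxy-2-oxoethyl)pyridin-4-yl]acetate | COC(=O)Cc1cnc(Cl)cc1CC(=O)OC(C)(C)C | intermediate
7 | tert-butyl 3-chloro-6-oxo-6,7-dihydro-5H-cyclopenta[c]pyridine-5-carboxylate (racemic, enolised) | Clc1cc2c(cn1)CC(=O)C2C(=O)OC(C)(C)C | intermediate
8 | tert-butyl (5R)-3-chloro-5-hydroxy-6-oxo-6,7-dihydro-5H-cyclopenta[c]pyridine-5-carboxylate | Clc1cc2c(cn1)CC(=O)[C@@]2(O)C(=O)OC(C)(C)C | intermediate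
9 | tert-butyl (5R)-3-chloro-6-oxo-5-[(triethylsilyl)oxy]-6,7-dihydro-5H-cyclopenta[c]pyridine-5-carboxylate | Clc1cc2c(cn1)CC(=O)[C@@]2(O[Si](CC)(CC)CC)C(=O)OC(C)(C)C | intermediate
10 | tert-butyl (5R)-3-chloro-5-[(triethylsilyl)oxy]-6-{[(trifluoromethyl)sulfonyl]oxy}-5H-cyclopenta[c]pyridine-5-carboxylate | Clc1cc2c(cn1)C=C(OS(=O)(=O)C(F)(F)F)[C@@]2(O[Si](CC)(CC)CC)C(=O)OC(C)(C)C | intermediate
11 | tert-butyl (5S)-3-chloro-6-methyl-5-[(triethylsilyl)oxy]-5H-cyclopenta[c]pyridine-5-carboxylate | Clc1cc2c(cn1)C=C(C)[C@@]2(O[Si](CC)(CC)CC)C(=O)OC(C)(C)C | intermediate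
12 | trimethylsilyl (5S)-3-chloro-6-methyl-5-[(triethylsilyl)oxy]-5H-cyclopenta[c]pyridine-5-carboxylate | Clc1cc2c(cn1)C=C(C)[C@@]2(O[Si](CC)(CC)CC)C(=O)O[Si](C)(C)C | intermediate
13 | (5S)-3-chloro-6-methyl-5-[(triethylsilyl)oxy]-5H-cyclopenta[c]pyridine-5-carboxylic acid | Clc1cc2c(cn1)C=C(C)[C@@]2(O[Si](CC)(CC)CC)C(=O)O | intermediate
14 | (5R,6S,7S)-3-chloro-6-hydroxy-7-iodo-6-methyl-5-[(triethylsilyl)oxy]-6,7-dihydro-5H-cyclopenta[c]pyridine-5-carboxylic acid β-lactone | Clc1cc2c(cn1)[C@H](I)[C@@]3(C)OC(=O)[C@@]23O[Si](CC)(CC)CC | intermediate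
15 | dimethylsulfonium-oxy analogue of 14 at C7 (iodine replaced by OSMe2+), tetrafluoroborate, C7 configuration not defined | Clc1cc2c(cn1)C(O[S+](C)C)[C@@]3(C)OC(=O)[C@@]23O[Si](CC)(CC)CC.F[B-](F)(F)F | intermediate
16 | (5R,6S)-3-chloro-6-hydroxy-6-methyl-7-oxo-5-[(triethylsilyl)oxy]-6,7-dihydro-5H-cyclopenta[c]pyridine-5-carboxylic acid β-lactone | Clc1cc2c(cn1)C(=O)[C@@]3(C)OC(=O)[C@@]23O[Si](CC)(CC)CC | intermediate
17 | methyl (5R,6S)-3-chloro-6-hydroxy-6-methyl-7-oxo-5-[(triethylsilyl)oxy]-6,7-dihydro-5H-cyclopenta[c]pyridine-5-carboxylate | Clc1cc2c(cn1)C(=O)[C@@](C)(O)[C@@]2(O[Si](CC)(CC)CC)C(=O)OC | intermediate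
18 | methyl (5R,6S)-6-(acetyloxy)-3-chloro-6-methyl-7-oxo-5-[(triethylsilyl)oxy]-6,7-dihydro-5H-cyclopenta[c]pyridine-5-carboxylate | Clc1cc2c(cn1)C(=O)[C@@](C)(OC(C)=O)[C@@]2(O[Si](CC)(CC)CC)C(=O)OC | intermediate
19 | (S)-2-methylbutan-1-ol | CC[C@H](C)CO | starting material
20 | ethyl 2-(triphenyl-λ5-phosphanylidene)propanoate | CCOC(=O)C(C)=P(c1ccccc1)(c1ccccc1)c1ccccc1 | starting material
21 | (S)-2-methylbutanal | CC[C@H](C)C=O | intermediate
22 | ethyl (2E,4S)-2,4-dimethylhex-2-enoate | CC[C@H](C)/C=C(C)/C(=O)OCC | intermediate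
23 | (2E,4S)-2,4-dimethylhex-2-en-1-ol | CC[C@H](C)/C=C(C)/CO | intermediate
24 | (2E,4S)-2,4-dimethylhex-2-enal | CC[C@H](C)/C=C(C)/C=O | intermediate
25 | 2,2'-methylenebis(4,4,5,5-tetramethyl-1,3,2-dioxaborolane) | CC1(C)OB(CB2OC(C)(C)C(C)(C)O2)OC1(C)C | starting material
26 | 2-[(1E,3E,5S)-3,5-dimethylhepta-1,3-dien-1-yl]-4,4,5,5-tetramethyl-1,3,2-dioxaborolane | CC[C@H](C)/C=C(C)/C=C/B1OC(C)(C)C(C)(C)O1 | intermediate
27 | methyl (5R,6S)-6-(acetyloxy)-3-[(1E,3E,5S)-3,5-dimethylhepta-1,3-dien-1-yl]-6-methyl-7-oxo-5-[(triethylsilyl)oxy]-6,7-dihydro-5H-cyclopenta[c]pyridine-5-carboxylate | CC[C@H](C)/C=C(C)/C=C/c1cc2c(cn1)C(=O)[C@@](C)(OC(C)=O)[C@@]2(O[Si](CC)(CC)CC)C(=O)OC | intermediate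
28 | methyl (5R,6S)-6-(acetyloxy)-3-[(1E,3E,5S)-3,5-dimethylhepta-1,3-dien-1-yl]-5-hydroxy-6-methyl-7-oxo-6,7-dihydro-5H-cyclopenta[c]pyridine-5-carboxylate | CC[C@H](C)/C=C(C)/C=C/c1cc2c(cn1)C(=O)[C@@](C)(OC(C)=O)[C@@]2(O)C(=O)OC | target

Total steps: 18. Longest linear sequence: 14 (steps 1–12, 17 and 18); steps 13–16 form the side-chain branch.

Steps most likely to fail

Step 9. The iodonium carboxylate may lose carbon dioxide instead of closing (iododecarboxylation toward a C5=C6 silyl enol ether), the carboxylate may decarboxylate beforehand because the resulting aza-indenyl anion is aromatic, and the lactone may revert if iodide is not removed. The fallback sets out from acid 13. Me3SiCHN2 (toluene/MeOH, 0 °C) should give methyl (5S)-3-chloro-6-methyl-5-[(triethylsilyl)oxy]-5H-cyclopenta[c]pyridine-5-carboxylate F1. Dihydroxylation with OsO4 (cat.) and N-methylmorpholine N-oxide in acetone/water, expected on the face away from the allylic silyloxy group, should give methyl (5R,6R,7R)-3-chloro-6,7-dihydroxy-6-methyl-5-[(triethylsilyl)oxy]-6,7-dihydro-5H-cyclopenta[c]pyridine-5-carboxylate F2. IBX in DMSO then oxidises only the secondary benzylic C7 alcohol, and the route is rejoined at 17, so that steps 9 to 11 are bypassed.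

Step 10. Substitution at C7 may stall, since the carbon is flanked by the quaternary C6 and its cation is poorly stabilised by the chloropyridine ring; slow ionisation would leave time for opening of the β-lactone. The fallback sets out from iodide 14. Bu3SnH and excess TEMPO (benzene, 60 °C) should break the C–I bond homolytically and trap the C7 radical as (5R,6R)-3-chloro-6-hydroxy-6-methyl-7-[(2,2,6,6-tetramethylpiperidin-1-yl)oxy]-5-[(triethylsilyl)oxy]-6,7-dihydro-5H-cyclopenta[c]pyridine-5-carboxylic acid β-lactone F3. mCPBA (CH2Cl2, 0 °C) then oxidises the alkoxyamine nitrogen and Cope-type elimination gives the ketone, returning to the route at 16.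

Step 4. Face discrimination by the ion pair may be poor for this strongly enolised aza-2-indanone ester, and the acidic C7 position of the product may be oxidised further. The fallback sets out from 7. Dimethyldioxirane (acetone, 0 °C) should give racemic tert-butyl 3-chloro-5-hydroxy-6-oxo-6,7-dihydro-5H-cyclopenta[c]pyridine-5-carboxylate F4. Preparative SFC on a chiral stationary phase separates 8 from tert-butyl (5S)-3-chloro-5-hydroxy-6-oxo-6,7-dihydro-5H-cyclopenta[c]pyridine-5-carboxylate F5, and the route continues from 8.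

Further compounds
F1 | step 9 | methyl (5S)-3-chloro-6-methyl-5-[(triethylsilyl)oxy]-5H-cyclopenta[c]pyridine-5-carboxylate | Clc1cc2c(cn1)C=C(C)[C@@]2(O[Si](CC)(CC)CC)C(=O)OC
F2 | step 9 | methyl (5R,6R,7R)-3-chloro-6,7-dihydroxy-6-methyl-5-[(triethylsilyl)oxy]-6,7-dihydro-5H-cyclopenta[c]pyridine-5-carboxylate | Clc1cc2c(cn1)[C@@H](O)[C@@](C)(O)[C@@]2(O[Si](CC)(CC)CC)C(=O)OC
F3 | step 10 | (5R,6R)-3-chloro-6-hydroxy-6-methyl-7-[(2,2,6,6-tetramethylpiperidin-1-yl)oxy]-5-[(triethylsilyl)oxy]-6,7-dihydro-5H-cyclopenta[c]pyridine-5-carboxylic acid β-lactone (C7 epimers) | Clc1cc2c(cn1)C(ON4C(C)(C)CCCC4(C)C)[C@@]3(C)OC(=O)[C@@]23O[Si](CC)(CC)CC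
F4 | step 4 | racemic tert-butyl 3-chloro-5-hydroxy-6-oxo-6,7-dihydro-5H-cyclopenta[c]pyridine-5-carboxylate | Clc1cc2c(cn1)CC(=O)C2(O)C(=O)OC(C)(C)C
F5 | step 4 | tert-butyl (5S)-3-chloro-5-hydroxy-6-oxo-6,7-dihydro-5H-cyclopenta[c]pyridine-5-carboxylate | Clc1cc2c(cn1)CC(=O)[C@]2(O)C(=O)OC(C)(C)C
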